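## The problem

Compound 11 is a furan that carries a 1,4-benzoquinone ring on one α-carbon (C5 in the locants used here) and a six-carbon chain on the β-carbon across the ring (C3). The first carbon of that chain is an esterified carbinol. The two rings are joined by a single C–C bond, so the skeleton amounts to one biaryl-type bond plus one chain.

The only stereocentre is the carbinol carbon, (R)-configured and bonded to the furan, the isovalerate oxygen and a CH2 group. Nothing else in the molecule can direct it, so a catalyst must set it. It must then be kept from ionising, because a furan-stabilised cation at this carbon would racemise or eliminate.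

The chain ends in a CH=CMe2 unit homoallylic to the oxygen. A prenyl metal cannot deliver this arrangement to an aldehyde, since such reagents react through their γ-carbon and give the 1,1-dimethylallyl isomer.

The quinone is an oxidant and a Michael acceptor and will not survive organometallic reagents, hydride donors or hydroxide. It must therefore travel in masked form and be released last. The furan and the trisubstituted alkene limit how harsh that release may be.

The feature that opens the route is the O–C1–C2 array of the chain. C1 (the stereocentre) and C2 (the CH2 group) are the two carbons of a terminal oxirane, and C2 is bonded to the sp2 carbon C3 of the alkene. Cutting C2–C3 gives a furyl oxirane and a 2-methylprop-1-enyl metal, an sp2 nucleophile with no allylic position through which it could transpose.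

## Retrosynthesis

Quinone 11 is traced first to the hydroquinone dimethyl ether 10. No C–C bond is cut; the two C=O groups are exchanged for two aryl–OMe groups. The dimethyl ether is inert to every earlier reagent and comes ready-made in a commercial boronic acid. Acetal-type masks would have to be removed by acid next to an ionisable furylic ester. The forward step asks the oxidant to choose the 1,4-dimethoxy ring over the furan and the trisubstituted alkene.

Ester 10 is cut at the acyl–oxygen bond into alcohol 8 and 3-methylbutanoyl chloride 9. With acylation placed after all organometallic chemistry, the ester never meets a strong nucleophile. The reaction touches only the O–H bond, so the configuration of 8 is carried over.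

Alcohol 8 is cut between C2 (the CH2 group) and C3 (the alkene CH) into oxirane 6 and 2-methylprop-1-enylmagnesium bromide 7. The neighbouring cuts are worse:
- C1–C2 leads to a furan aldehyde and a prenyl metal, which would return the branched isomer by γ-attack.
- The bond from furan C3 to C1 leads to a furyl metal and a β,γ-unsaturated aldehyde that slips into conjugation, with the stereocentre still to be made.
- A cut through the C=C bond needs a β-hydroxy aldehyde prone to elimination.

The chosen cut removes the whole isobutenyl unit as a purchasable reagent. It leaves a precursor in which the stereocentre is locked in a three-membered ring. The forward reaction must deliver the alkenyl group to the CH2 carbon only and must leave the C–O bond at the stereocentre intact.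

Oxirane 6 is opened in the retrosynthetic sense at its CH2–O bond to chlorohydrin 5. Removing the carbinol hydrogen then leads to the achiral chloroketone 4. The stereocentre thus comes from a catalyst-controlled hydride transfer to an aryl-type ketone, a reduction with a well-understood sense of induction. Direct asymmetric epoxidation of a terminal vinylfuran offers nothing as dependable. The forward sequence needs high facial selectivity and a ring closure in which oxygen, not the stereocentre, does the displacing.

Chloroketone 4 is cut between the carbonyl carbon and the CH2Cl carbon into methyl ester 3 and a chloromethyl anion equivalent. Chlorinating a methyl ketone instead would bring electrophilic chlorine to a molecule with two electron-rich rings. The carbenoid route forms the C–C bond and needs no oxidant. The forward step requires the tetrahedral adduct to hold until the quench so that only one carbenoid adds.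

Ester 3 is cut at the bond between furan C5 and the benzene ring into methyl 5-bromofuran-3-carboxylate 1 and (2,5-dimethoxyphenyl)boronic acid 2. Both are simple, and the bromide fixes which α-carbon of the furan carries the aryl ring. Electrophilic substitution on a 3-acylfuran would leave that question open. The forward coupling only has to tolerate a methyl ester.

## Roads not taken

Alternative 1: The furan is cut at its C3=C4 bond. A bis-allylic ether A2 holds a vinyl group on the aryl-bearing carbon and a 1,1-disubstituted alkene on the other arm. Ring-closing metathesis with second-generation Grubbs catalyst closes it to the 2,5-dihydrofuran A1, which must then be dehydrogenated to reach ester 10.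
- Merits: the 2,4-substitution pattern of the furan is fixed by construction. No brominated furan is needed, and the regiochemical question of an epoxide opening never arises. In these two respects it is the safer plan.
- Weak points: A1 sits one oxidation level below the furan, so an extra dehydrogenation must be run beside an allylic ester that can ionise or eliminate. Closure onto a 1,1-disubstituted alkene is slow, and the prenyl alkene is a second metathesis partner. A2 already contains the stereocentre as the ester of a 2-substituted allylic alcohol, so the homoallylic CH=CMe2 problem returns in a less favourable setting.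
- Comparison: the chosen plan sets against it a furan that is bought with its substitution in place, two fewer redox operations, and a stereocentre made by reducing an aryl-type ketone.

Alternative 2: The six-membered ring is built by a Dötz benzannulation. The carbene complex (CO)5Cr=C(OMe)CH=CH2 A4 and the 2-ethynylfuran ester A5 combine with uptake of one CO ligand to give the 4-methoxyphenol A3, which is then oxidised to 11.
- Merits: the regiochemistry is secure, since a terminal alkyne places its substituent next to the phenol. A 4-methoxyphenol is oxidised to a quinone under milder conditions than a bis-methyl ether. In that last step this road is better than the chosen one.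
- Weak points: chromium is used stoichiometrically to build a benzene ring that can be bought. The parent vinyl carbene complex is among the least well-behaved of its class. A5 must already carry the complete chiral ester side chain on a fragile ethynylfuran, so the stereocentre and the chain still have to be made, and earlier.
- Comparison: the chosen plan accepts a harsher final oxidation. In return it has a purchasable arene, catalytic metals only and a shorter sequence.

Alternative 3: The bond from furan C3 to the stereocentre is cut. The racemic 1-chloroalkyl ester A7 and the furylzinc chloride A8 are coupled with NiBr2(diglyme) and a chiral bis(oxazoline) ligand to give A6, which is the same compound as ester 10.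
- Merits: one step forms the C–C bond, sets the stereocentre and delivers the ester. On paper this is the shortest and most convergent road, and if it worked it would save about two steps.
- Weak points: A7 derives from 4-methylpent-3-enal A9, a β,γ-unsaturated aldehyde that isomerises easily, and A7 itself is moisture-sensitive. A8 requires a 2-arylfuran metalated at C4, which is harder to reach than bromo ester 1. The selectivity of such enantioconvergent couplings for a heteroarylzinc of this shape and a radical partner with a pendant alkene cannot be predicted from close analogies.
- Comparison: the chosen plan sets against it stereocontrol from a reduction with a reliable model, and bond formations that can each be checked separately.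

Key step: step 4

## Route

Remark on the chemistry: methyl 5-bromofuran-3-carboxylate (1) is taken as a purchasable building block whose bromine already sits on the furan carbon that must carry the aryl ring.

Step 1
Reactants: 1 methyl 5-bromofuran-3-carboxylate; 2 (2,5-dimethoxyphenyl)boronic acid
Product: 3 methyl 5-(2,5-dimethoxyphenyl)furan-3-carboxylate
Conditions: Pd(dppf)Cl2 (3 mol %), K2CO3, 1,4-dioxane/H2O, 80 °C
Reagents that add atoms: none
Why: Suzuki–Miyaura coupling; the C–Br bond at the furan α-carbon adds readily to zerovalent palladium and the boronic acid transmetalates under aqueous carbonate, while the methyl ester tolerates the short heating. The position of the aryl ring is fixed by the bromide.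

Step 2
Reactants: 3 methyl 5-(2,5-dimethoxyphenyl)furan-3-carboxylate
Product: 4 2-chloro-1-[5-(2,5-dimethoxyphenyl)furan-3-yl]ethan-1-one
Conditions: ICH2Cl, MeLi·LiBr, THF, −78 °C; AcOH quench at −78 °C
Reagents that add atoms: chloroiodomethane, ClCI
Why: Acylation of chloromethyllithium by an ester (halomethyllithium homologation); iodine–lithium exchange between MeLi and ICH2Cl outruns attack of MeLi on the ester, and the tetrahedral lithium alkoxide holds at −78 °C until the cold acid quench, so the ketone appears only after the carbenoid is gone. No electrophilic chlorine is used, which spares the furan and the dimethoxyarene.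

Step 3
Reactants: 4 2-chloro-1-[5-(2,5-dimethoxyphenyl)furan-3-yl]ethan-1-one
Product: 6 (2S)-2-[5-(2,5-dimethoxyphenyl)furan-3-yl]oxirane, via (S)-chlorohydrin 5 (not isolated)
Conditions: RuCl(p-cymene)[(R,R)-TsDPEN] (1 mol %), HCO2H/Et3N (5:2), EtOAc, rt; then 2 M aq NaOH, THF, 0 °C
Reagents that add atoms: none
Why: Asymmetric transfer hydrogenation of the Noyori type on an aryl chloromethyl ketone, then Williamson-type closure of the chlorohydrin; with the (R,R) ligand hydride goes to the face that gives (R)-1-arylethanols from aryl methyl ketones, the furan taking the aryl position beside the p-cymene ligand, and this is the (S)-chlorohydrin 5 because CH2Cl outranks the furyl carbon. The alkoxide then displaces chloride at the CH2 carbon (3-exo-tet) without touching the stereocentre, so 6 is (S).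

Step 4
Reactants: 6 (2S)-2-[5-(2,5-dimethoxyphenyl)furan-3-yl]oxirane; 7 2-methylprop-1-enylmagnesium bromide
Product: 8 (1R)-1-[5-(2,5-dimethoxyphenyl)furan-3-yl]-4-methylpent-3-en-1-ol
Conditions: CuI (10 mol %), THF, −40 to −20 °C, 6 added slowly to 7 (2 equiv); aq NH4Cl
Reagents that add atoms: none
Why: CuI and 7 form a magnesium alkenylcuprate whose filled copper d orbital attacks the oxirane C–O σ* at the CH2 carbon from the rear (SN2-type oxidative addition); the resulting alkyl(alkenyl) species of trivalent copper reductively eliminates to form the C2–C3 bond and returns monovalent copper. The closest known reaction type is the copper-catalysed opening of monosubstituted oxiranes, aryl-substituted ones included, by alkenyl Grignard reagents at the unsubstituted carbon. No ring is closed and no stereocentre is created: the C–O bond at the carbinol carbon is never broken, so the configuration from step 3 is kept, and the descriptor changes from S in 6 to R in 8 only because the CH2 group loses its oxygen and drops below the furyl carbon in priority. The nucleophile is bound to copper through an sp2 carbon, so CH=CMe2 is transferred as such, and the two methyl groups are identical, so no alkene geometry is at stake. The step needs regioselectivity for CH2 over the furyl-bearing carbon and must avoid Lewis-acid pathways (bromohydrin formation, Meinwald rearrangement to an aldehyde that the Grignard reagent would capture). In the substrate the CH2 terminus is unhindered, the oxirane hangs on the furan β-carbon, and the electron-rich aryl ring at C5 is not in through-conjugation with the carbinol carbon, so positive charge builds up there only modestly; THF as donor solvent, low temperature and slow addition of 6 to excess cuprate keep the reaction on the SN2 path. Furan C–H bonds and aryl methyl ethers are inert to 7 and 6 has no acidic proton.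

Step 5
Reactants: 8 (1R)-1-[5-(2,5-dimethoxyphenyl)furan-3-yl]-4-methylpent-3-en-1-ol; 9 3-methylbutanoyl chloride
Product: 10 (1R)-1-[5-(2,5-dimethoxyphenyl)furan-3-yl]-4-methylpent-3-en-1-yl 3-methylbutanoate
Conditions: pyridine, DMAP (cat.), CH2Cl2, 0 °C to rt
Reagents that add atoms: none
Why: Acylation of a secondary alcohol by an acid chloride under nucleophilic catalysis by DMAP; only the O–H bond reacts, so the (R) configuration is retained, and the basic medium never exposes the furylic C–O bond to acid.

Step 6
Reactants: 10 (1R)-1-[5-(2,5-dimethoxyphenyl)furan-3-yl]-4-methylpent-3-en-1-yl 3-methylbutanoate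
Product: 11 (1R)-1-[5-(3,6-dioxocyclohexa-1,4-dien-1-yl)furan-3-yl]-4-methylpent-3-en-1-yl 3-methylbutanoate
Conditions: (NH4)2Ce(NO3)6 (2.5 equiv), MeCN/H2O, 0 °C
Reagents that add atoms: water, O
Why: Oxidative demethylation of a hydroquinone dimethyl ether; two one-electron oxidations by tetravalent cerium and ipso attack of water at the two methoxy-bearing carbons release methanol and leave the quinone. This oxidation is established for 1,4-dimethoxyarenes carrying a 1-acyloxy-4-methylpent-3-enyl chain and for dimethoxyarenes fused to a furan, the 1,4-dimethoxy ring being the most easily oxidised part of 10; short contact at 0 °C limits acid exposure of the furylic ester.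

## Compound list

1 | methyl 5-bromofuran-3-carboxylate | COC(=O)c1coc(Br)c1 | starting material
2 | (2,5-dimethoxyphenyl)boronic acid | COc1ccc(OC)c(c1)B(O)O | starting material
3 | methyl 5-(2,5-dimethoxyphenyl)furan-3-carboxylate | COC(=O)c1coc(-c2cc(OC)ccc2OC)c1 | intermediate
4 | 2-chloro-1-[5-(2,5-dimethoxyphenyl)furan-3-yl]ethan-1-one | ClCC(=O)c1coc(-c2cc(OC)ccc2OC)c1 | intermediate
5 | (1S)-2-chloro-1-[5-(2,5-dimethoxyphenyl)furan-3-yl]ethan-1-ol | O[C@H](CCl)c1coc(-c2cc(OC)ccc2OC)c1 | intermediate
6 | (2S)-2-[5-(2,5-dimethoxyphenyl)furan-3-yl]oxirane | C1O[C@H]1c1coc(-c2cc(OC)ccc2OC)c1 | intermediate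
7 | 2-methylprop-1-enylmagnesium bromide | CC(C)=C[Mg]Br | starting material
8 | (1R)-1-[5-(2,5-dimethoxyphenyl)furan-3-yl]-4-methylpent-3-en-1-ol | CC(C)=CC[C@@H](O)c1coc(-c2cc(OC)ccc2OC)c1 | intermediate
9 | 3-methylbutanoyl chloride | CC(C)CC(Cl)=O | starting material
10 | (1R)-1-[5-(2,5-dimethoxyphenyl)furan-3-yl]-4-methylpent-3-en-1-yl 3-methylbutanoate | CC(C)=CC[C@@H](OC(=O)CC(C)C)c1coc(-c2cc(OC)ccc2OC)c1 | intermediate
11 | (1R)-1-[5-(3,6-dioxocyclohexa-1,4-dien-1-yl)furan-3-yl]-4-methylpent-3-en-1-yl 3-methylbutanoate | CC(C)=CC[C@@H](OC(=O)CC(C)C)c1coc(C2=CC(=O)C=CC2=O)c1 | target

## Step count and risks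

Total step count: 6. Longest linear sequence: 6 steps, from 1 to 11.

Step 4 (key step). The likely failure is loss of regiocontrol in the ring opening. If magnesium halide from the Schlenk equilibrium activates the oxirane oxygen before the cuprate arrives, the C–O bond at the furyl-bearing carbon stretches. The alkenyl group or bromide then enters at that carbon, or a hydride shift gives an aldehyde that the Grignard reagent captures. Oxirane 6 is also acid-sensitive and should be passed through Et3N-deactivated silica and used at once.

The fallback forms the chain by allylation and sets out from ester 3. Reduction with i-Bu2AlH (CH2Cl2, −78 to 0 °C) gives [5-(2,5-dimethoxyphenyl)furan-3-yl]methanol F1, and MnO2 (CH2Cl2) oxidises it to 5-(2,5-dimethoxyphenyl)furan-3-carbaldehyde F2. Brown allylation with (+)-Ipc2B(allyl), the reagent made from (−)-α-pinene that adds to the Re face of aryl aldehydes (Et2O, −78 °C), should give (1R)-1-[5-(2,5-dimethoxyphenyl)furan-3-yl]but-3-en-1-ol F3. Cross-metathesis of F3 with excess 2-methylbut-2-ene and second-generation Grubbs catalyst (CH2Cl2, 40 °C) turns CH=CH2 into CH=CMe2 and returns to the route at alcohol 8. A symmetrical allyl group cannot give a transposed isomer.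

Step 6. The likely failure is oxidation at the wrong site. The radical cation is spread over the benzene and furan rings, and capture by water at the free furan α-carbon would open or over-oxidise the furan. The nitric acid formed may also ionise the furylic ester and erode the configuration.

The fallback masks the hydroquinone as its bis(methoxymethyl) ether, so that the last operation is the mild oxidation of a free hydroquinone. It sets out from bromo ester 1 and comes back at target 11.
- Suzuki–Miyaura coupling under the conditions of step 1 with [2,5-bis(methoxymethoxy)phenyl]boronic acid F4 (from directed ortho-lithiation and borylation of the corresponding bis-ether) gives methyl 5-[2,5-bis(methoxymethoxy)phenyl]furan-3-carboxylate F5.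
- The chemistry of steps 2 to 5 is applied unchanged. It leads through 1-{5-[2,5-bis(methoxymethoxy)phenyl]furan-3-yl}-2-chloroethan-1-one F6 and the non-isolated (1S)-1-{5-[2,5-bis(methoxymethoxy)phenyl]furan-3-yl}-2-chloroethan-1-ol F7 to (2S)-2-{5-[2,5-bis(methoxymethoxy)phenyl]furan-3-yl}oxirane F8.
- It continues to (1R)-1-{5-[2,5-bis(methoxymethoxy)phenyl]furan-3-yl}-4-methylpent-3-en-1-ol F9 and (1R)-1-{5-[2,5-bis(methoxymethoxy)phenyl]furan-3-yl}-4-methylpent-3-en-1-yl 3-methylbutanoate F10.
- TMSOTf with 2,2'-bipyridyl (CH2Cl2, 0 °C), then water, removes both acetals under buffered conditions. This gives (1R)-1-[5-(2,5-dihydroxyphenyl)furan-3-yl]-4-methylpent-3-en-1-yl 3-methylbutanoate F11.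
- Ag2O in Et2O oxidises F11 to 11.

Step 2. The likely failure is breakdown of the tetrahedral adduct before the quench, which exposes the ketone to a second carbenoid addition. α-Elimination of the carbenoid before it finds the moderately electrophilic furoate is also possible.

The fallback sets out from ester 3. Dimethylsulfoxonium methylide (from Me3S(O)I and KOt-Bu, THF, reflux) is acylated by the ester to give the stable 2-[dimethyl(oxo)-λ6-sulfanylidene]-1-[5-(2,5-dimethoxyphenyl)furan-3-yl]ethan-1-one F12. HCl in dioxane/THF at about 60 °C protonates the ylide carbon, and chloride displaces dimethyl sulfoxide. This returns to the route at chloroketone 4.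

Step 3. The likely failures are imperfect facial discrimination, because a 5-arylfuran-3-yl group is not a phenyl group, and displacement of chloride by formate before reduction. Loss of the acid-sensitive oxirane on isolation is a further risk.

The fallback replaces asymmetric reduction by resolution and sets out from chloroketone 4. NaBH4 (MeOH, 0 °C) gives racemic 2-chloro-1-[5-(2,5-dimethoxyphenyl)furan-3-yl]ethan-1-ol F13, and aqueous NaOH closes it to racemic 2-[5-(2,5-dimethoxyphenyl)furan-3-yl]oxirane F14. Jacobsen hydrolytic kinetic resolution follows with (S,S)-(salen)Co(OAc) (salen = N,N'-bis(3,5-di-tert-butylsalicylidene)cyclohexane-1,2-diamine dianion, trivalent cobalt) and about half an equivalent of water. This should hydrolyse the (R)-oxirane to its diol and leave the (S)-oxirane, returning to the route at 6 at the cost of half the material.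

## Further compounds

F1 | step 4 | [5-(2,5-dimethoxyphenyl)furan-3-yl]methanol | OCc1coc(-c2cc(OC)ccc2OC)c1
F2 | step 4 | 5-(2,5-dimethoxyphenyl)furan-3-carbaldehyde | O=Cc1coc(-c2cc(OC)ccc2OC)c1
F3 | step 4 | (1R)-1-[5-(2,5-dimethoxyphenyl)furan-3-yl]but-3-en-1-ol | C=CC[C@@H](O)c1coc(-c2cc(OC)ccc2OC)c1
F4 | step 6 | [2,5-bis(methoxymethoxy)phenyl]boronic acid | COCOc1ccc(OCOC)c(c1)B(O)O
F5 | step 6 | methyl 5-[2,5-bis(methoxymethoxy)phenyl]furan-3-carboxylate | COC(=O)c1coc(-c2cc(OCOC)ccc2OCOC)c1
F6 | step 6 | 1-{5-[2,5-bis(methoxymethoxy)phenyl]furan-3-yl}-2-chloroethan-1-one | ClCC(=O)c1coc(-c2cc(OCOC)ccc2OCOC)c1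
F7 | step 6 | (1S)-1-{5-[2,5-bis(methoxymethoxy)phenyl]furan-3-yl}-2-chloroethan-1-ol | O[C@H](CCl)c1coc(-c2cc(OCOC)ccc2OCOC)c1
F8 | step 6 | (2S)-2-{5-[2,5-bis(methoxymethoxy)phenyl]furan-3-yl}oxirane | C1O[C@H]1c1coc(-c2cc(OCOC)ccc2OCOC)c1
F9 | step 6 | (1R)-1-{5-[2,5-bis(methoxymethoxy)phenyl]furan-3-yl}-4-methylpent-3-en-1-ol | CC(C)=CC[C@@H](O)c1coc(-c2cc(OCOC)ccc2OCOC)c1
F10 | step 6 | (1R)-1-{5-[2,5-bis(methoxymethoxy)phenyl]furan-3-yl}-4-methylpent-3-en-1-yl 3-methylbutanoate | CC(C)=CC[C@@H](OC(=O)CC(C)C)c1coc(-c2cc(OCOC)ccc2OCOC)c1
F11 | step 6 | (1R)-1-[5-(2,5-dihydroxyphenyl)furan-3-yl]-4-methylpent-3-en-1-yl 3-methylbutanoate | CC(C)=CC[C@@H](OC(=O)CC(C)C)c1coc(-c2cc(O)ccc2O)c1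
F12 | step 2 | 2-[dimethyl(oxo)-λ6-sulfanylidene]-1-[5-(2,5-dimethoxyphenyl)furan-3-yl]ethan-1-one | C[S+](C)(=O)[CH-]C(=O)c1coc(-c2cc(OC)ccc2OC)c1
F13 | step 3 | 2-chloro-1-[5-(2,5-dimethoxyphenyl)furan-3-yl]ethan-1-ol (racemic) | OC(CCl)c1coc(-c2cc(OC)ccc2OC)c1
F14 | step 3 | 2-[5-(2,5-dimethoxyphenyl)furan-3-yl]oxirane (racemic) | C1OC1c1coc(-c2cc(OC)ccc2OC)c1
A1 | alternative 1 | (1R)-1-[5-(2,5-dimethoxyphenyl)-2,5-dihydrofuran-3-yl]-4-methylpent-3-en-1-yl 3-methylbutanoate | C1OC(C=C1[C@@H](CC=C(C)C)OC(=O)CC(C)C)c1cc(OC)ccc1OC
A2 | alternative 1 | (3R)-2-({[1-(2,5-dimethoxyphenyl)prop-2-en-1-yl]oxy}methyl)-6-methylhepta-1,5-dien-3-yl 3-methylbutanoate | C=CC(OCC(=C)[C@@H](CC=C(C)C)OC(=O)CC(C)C)c1cc(OC)ccc1OC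
A3 | alternative 2 | (1R)-1-[5-(2-hydroxy-5-methoxyphenyl)furan-3-yl]-4-methylpent-3-en-1-yl 3-methylbutanoate | CC(C)=CC[C@@H](OC(=O)CC(C)C)c1coc(-c2cc(OC)ccc2O)c1
A4 | alternative 2 | pentacarbonyl(1-methoxyprop-2-en-1-ylidene)chromium, (CO)5Cr=C(OMe)CH=CH2 | COC(C=C)=[Cr](=C=O)(=C=O)(=C=O)(=C=O)=C=O
A5 | alternative 2 | (1R)-1-(5-ethynylfuran-3-yl)-4-methylpent-3-en-1-yl 3-methylbutanoate | C#Cc1cc(co1)[C@@H](CC=C(C)C)OC(=O)CC(C)C
A6 | alternative 3 | (1R)-1-[5-(2,5-dimethoxyphenyl)furan-3-yl]-4-methylpent-3-en-1-yl 3-methylbutanoate | CC(C)=CC[C@@H](OC(=O)CC(C)C)c1coc(-c2cc(OC)ccc2OC)c1
A7 | alternative 3 | 1-chloro-4-methylpent-3-en-1-yl 3-methylbutanoate (racemic) | CC(C)=CCC(Cl)OC(=O)CC(C)C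
A8 | alternative 3 | [5-(2,5-dimethoxyphenyl)furan-3-yl]zinc chloride | Cl[Zn]c1coc(-c2cc(OC)ccc2OC)c1
A9 | alternative 3 | 4-methylpent-3-enal | CC(C)=CCC=O
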